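## Analysis of the target

β-Collatolic acid (24) is a diaryl ether without any stereocentre. One half is a 6-methoxy-3-pentylisocoumarin: benzo ring A (C4a, C5, C6, C7, C8, C8a) fused to the lactone ring (C1, O2, C3, C4), with the ether oxygen on C8, next to the lactone carbonyl. The other half, ring B, is a 4,6-dihydroxybenzoic acid (C1′ to C6′) with a 2-oxoheptyl arm on C2′ and the ether oxygen on C3′, so this oxygen lies between the arm and the C4′ hydroxyl. Both halves are the same building block, a resorcylate with a CH2–CO–pentyl arm ortho to the carboxyl. In ring A it is closed to the enol lactone; in ring B it stays open as the keto acid, and the route has to preserve this difference. Sensitive groups are the enol lactone (opened by hydroxide or alkoxide, C3=C4 reducible), the benzylic ketone beside a free acid (lactol or second isocoumarin under dehydrating acid) and the electron-rich salicylic acid of ring B (decarboxylation on heating). The hard bond is C8–O–C3′: the oxygen is flanked by two ortho substituents on ring B and by the carboxyl-bearing carbon on ring A, and both rings are electron-rich. The plan rests on ring A being an orsellinate-type ring. Its carbons C8a, C8, C7, C6, C5 and C4a map onto a linear chain with oxygen on every second carbon. Because the C8 oxygen is arylated, the chain can carry C8 as an aryl enol ether of the ring B phenol, C6 and C4a as ketones and C8a as the α-carbon of an ester.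

## Retrosynthetic reasoning

24 is traced back to its tribenzyl derivative 23 by cutting the three benzyl–oxygen bonds. Hydrogenolysis is neutral, so the lactone, the ketone and the free salicylic acid appear only in the last step. A benzyl ester on ring B, not a tert-butyl ester, is what keeps the two halves different in the step before.

In 23 the lactone bond O2–C1 is cut, giving the keto acid 22, which comes from 21 by one acid treatment (tert-butyl ester and both dioxolanes). Only ring A then has a free carboxyl, so only ring A can be dehydrated to the enol lactone. The methyl ether of 21 is cut back to the phenol 20; C6–OH is the only free hydroxyl at that stage.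

Ring A of 20 is opened at C8a–C4a. This is the bond a polyketide aldol makes, and cutting it turns the arene into the open chain 18, in which C8 is already bonded to the ring B oxygen. What is gained is that no aryl–oxygen bond has to be made on a finished, crowded arene. The forward reaction must add the C8a carbanion to the C4a ketone and lose water. For that reason the ester is tert-butyl (no Claisen closure from C5) and the C3 ketone is a dioxolane (C4 stays singly activated). The ring B ketone is also kept as a dioxolane in 18, so that C4a is the only ketone in the molecule.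

18 is cut at C5–C4a into the methyl ketone 17 and the Weinreb amide 11. An ester condensation at C6 on a glutaconate-type diester would fail, because the CH2 between the enol ether and the ester is deprotonated first and that switches off both esters. The disconnection chosen makes use of this acidity: it is taken up as the first of two deprotonations, and the second gives the terminal carbanion at C5 that is acylated. Both double-bond tautomers and both geometries of 17 give the same dianion.

17 is cut at the C8–O bond into the ring B phenol 8 and the allene 16. The forward reaction is a conjugate addition of a phenoxide to the central carbon of an allene activated from both ends, which tolerates the two ortho substituents of 8 far better than a coupling at an arene carbon.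

16 is cut at its C=C bond into the acid 12 (as its ketene) and the ylide 13. The amide 11 goes back through the ester 10 to the keto ester 9, which already holds the pentyl ketone.

The phenol 8 goes back to the bromide 6 (C3′–O from C3′–Br through boron), 6 to the ketone 5, and 5 by the benzylic C–C bond to the toluate 3 and the amide 4. 3 comes from 2 by ring bromination and 2 from orsellinic acid 1 by threefold benzylation. The bromine is placed before the arm, so that the free position between the methyl and the benzyloxy group is used while the molecule is still simple.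

## Alternatives that were turned down

Alternative 1: Both CH2–CO bonds are cut at once. The diaryl ether A2, with an ortho-methyl group on each ring, would be deprotonated twice by a lithium amide base and both benzylic anions acylated with 4, giving A1. A1 is the same compound as 22, so this plan joins the chosen endgame two steps before the target.
- For it: it is shorter than the chosen route, it uses one acyl donor for both arms, and every reaction type is known. On these points it is stronger.
- Against it: A2 needs a bond between the di-ortho-substituted ring B oxygen and the ring A carbon ortho to the carboxyl, both on electron-rich rings, which is the hardest bond of the molecule made in the hardest way. The double lateral metalation needs a polyanion beside a benzyl ester, and mono- and bis-acylation have to be separated.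
- In its place the chosen strategy makes the ether bond by conjugate addition at an allene carbon under mild base and brings in the two arms separately and differently protected. The price is a ring closure that is less well precedented.

Alternative 2: Ring B is cut at C1′–C6′ and C3′–C4′. The acetoacetate A4 would add through its α-carbon to the acrylate A5 (built on the C8 oxygen of a finished isocoumarin), and its methyl carbon would then condense on the acrylate ester to give the cyclohexane-1,3-dione A3, which must be dehydrogenated to ring B.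
- For it: like the chosen plan it needs no aryl–oxygen coupling, and the Michael–Claisen annulation is a known way to such diones. On the ether bond the two plans are equally strong.
- Against it: A5 is a poor acceptor (donor oxygen on the α-carbon, a neopentyl-type β-substituent). The enol lactone must survive enolate and alkoxide. Three stereocentres are made only to be destroyed. A3 is one oxidation level below the arene, so an oxidant is needed, while loss of the aryloxide reaches an aromatic resorcylate without any oxidant and would cut the molecule in two.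
- In the chosen strategy the aldol product is already at the arene oxidation level and aromatizes by loss of water alone.

Alternative 3: Ring A is cut at C8–C8a. The triene A7, a 3-chloro-2-pyranone with a 2-methoxy-4-aryloxybutadienyl chain on C4a, would close thermally by a six-electron electrocyclization, and dehydrochlorination across C8–C8a would give A6. A6 is the same compound as 23.
- For it: the endgame is stronger than the chosen one. The lactone ring is present from the start, the ring A ketone never exists, and only the hydrogenolysis remains. No base is involved.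
- Against it: A7 holds two enol ethers and needs a defined geometry at C5=C6. Making it requires O-vinylation of the hindered phenol and a cross-coupling on a halogenated pyranone, which is a longer and less certain sequence than the two bond formations that lead from 8 to 18. The cyclization must also break the conjugation of the pyranone and competes with its cycloaddition chemistry at high temperature.
- The chosen strategy needs three more steps after ring closure, but its precursor is short to make and its alkene geometry corrects itself.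

Key step: step 11

## Route

Assumption: β-collatolic acid is treated as the open keto acid that is drawn (no lactol form).

Shorthand: ArB = 3-(benzyloxycarbonyl)-4,6-bis(benzyloxy)-2-[(2-pentyl-1,3-dioxolan-2-yl)methyl]phenyl, that is ring B of 8 without its hydroxyl. Chain atoms of 17, 18 and 19 carry the ring A labels they become (C8a, C8, C7, C6, C5, C4a, C4, C3).

Step 1
Reactants: 1 orsellinic acid (2,4-dihydroxy-6-methylbenzoic acid)
Product: 2 benzyl 2,4-bis(benzyloxy)-6-methylbenzoate
Conditions: BnBr (3.5 equiv), K2CO3, DMF, 60 °C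
Reagents that add atoms: benzyl bromide, BrCc1ccccc1
Why: Williamson alkylation of the carboxylate and both phenoxides; the carboxylate reacts first, which protects the acid against decarboxylation, and heating brings in the hydrogen-bonded ortho hydroxyl.

Step 2
Reactants: 2 benzyl 2,4-bis(benzyloxy)-6-methylbenzoate
Product: 3 benzyl 4,6-bis(benzyloxy)-3-bromo-2-methylbenzoate
Conditions: NBS (1.05 equiv), MeCN, 0 °C → rt, in the dark
Reagents that add atoms: N-bromosuccinimide, O=C1CCC(=O)N1Br
Why: Electrophilic aromatic bromination; C3′ (ortho to one benzyloxy group, para to the other, next to the methyl) should be preferred over C5′, which lies between two benzyloxy groups, as in 3,5-dialkoxytoluenes, and without a radical initiator the methyl group should stay untouched.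

Step 3
Reactants: 3 benzyl 4,6-bis(benzyloxy)-3-bromo-2-methylbenzoate; 4 N-methoxy-N-methylhexanamide
Product: 5 benzyl 4,6-bis(benzyloxy)-3-bromo-2-(2-oxoheptyl)benzoate
Conditions: LiN(iPr)2 (2.0 equiv), THF, −78 °C; then 4, −78 °C; aq. NH4Cl
Reagents that add atoms: none
Why: Lateral lithiation of an ortho-toluate and acylation with a Weinreb amide, whose chelated adduct stops at the ketone; the amide base does not exchange the bromine, no ring hydrogen is ortho to it, and the di-ortho-substituted ester is too hindered for self-condensation.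

Step 4
Reactants: 5 benzyl 4,6-bis(benzyloxy)-3-bromo-2-(2-oxoheptyl)benzoate
Product: 6 benzyl 4,6-bis(benzyloxy)-3-bromo-2-[(2-pentyl-1,3-dioxolan-2-yl)methyl]benzoate
Conditions: (Me3SiOCH2)2, Me3SiOTf (0.1 equiv), CH2Cl2, −78 → −20 °C; pyridine quench
Reagents that add atoms: 1,2-bis(trimethylsilyloxy)ethane, C[Si](C)(C)OCCO[Si](C)(C)C
Why: Silyl-triflate-catalysed ketalization under aprotic conditions at low temperature, which avoids the acid-induced closure of the keto ester to an isocoumarin that hot protic acid could cause.

Step 5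
Reactants: 6 benzyl 4,6-bis(benzyloxy)-3-bromo-2-[(2-pentyl-1,3-dioxolan-2-yl)methyl]benzoate
Product: 8 benzyl 4,6-bis(benzyloxy)-3-hydroxy-2-[(2-pentyl-1,3-dioxolan-2-yl)methyl]benzoate, via ring B pinacol boronate 7 (not isolated)
Conditions: B2pin2, Pd(OAc)2 (5 mol %), SPhos, KOAc, 1,4-dioxane, 90 °C; then H2O2 (30% aq.), NaOH (1 equiv), THF, 0 °C
Reagents that add atoms: bis(pinacolato)diboron, CC1(C)OB(OC1(C)C)B1OC(C)(C)C(C)(C)O1 (boryl group of 7 only); hydrogen peroxide, OO (oxygen of 8)
Why: Miyaura borylation followed by oxidative carbon-to-oxygen migration on boron; a bulky biarylphosphine is chosen because the bromide has two ortho substituents, and the hindered benzyl ester should survive the short cold peroxide treatment.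

Step 6
Reactants: 9 ethyl 3-oxooctanoate
Product: 10 ethyl (2-pentyl-1,3-dioxolan-2-yl)acetate
Conditions: HOCH2CH2OH, TsOH·H2O (cat.), toluene, reflux, Dean–Stark trap
Reagents that add atoms: ethylene glycol, OCCO
Why: Acid-catalysed ketalization of a β-keto ester with removal of water, a standard protection.

Step 7
Reactants: 10 ethyl (2-pentyl-1,3-dioxolan-2-yl)acetate
Product: 11 N-methoxy-N-methyl-2-(2-pentyl-1,3-dioxolan-2-yl)acetamide
Conditions: MeNHOMe·HCl, iPrMgCl, THF, −20 → 0 °C
Reagents that add atoms: N,O-dimethylhydroxylamine hydrochloride, CNOC.Cl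
Why: Aminolysis of the ester by the magnesium amide of N,O-dimethylhydroxylamine, the usual direct ester-to-Weinreb-amide conversion; the amide is too weakly basic to enolize the ester and open the dioxolane.

Step 8
Reactants: 12 3-tert-butoxy-3-oxopropanoic acid (mono-tert-butyl malonate); 13 1-(triphenyl-λ5-phosphanylidene)propan-2-one
Product: 16 tert-butyl 5-oxohexa-2,3-dienoate (racemic allene), via tert-butyl 3-chloro-3-oxopropanoate 14 (not isolated), via tert-butoxycarbonylketene 15 (not isolated)
Conditions: Me2C=C(Cl)NMe2, CH2Cl2, 0 °C; then 13, Et3N, CH2Cl2, −20 °C → rt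
Reagents that add atoms: 1-chloro-N,N,2-trimethylprop-1-en-1-amine, CC(C)=C(Cl)N(C)C (chlorine of 14 only)
Why: Neutral acid chloride formation keeps the tert-butyl ester intact; triethylamine turns the malonyl chloride into the ketene 15, and Wittig olefination of the ketene carbonyl by the stabilized ylide gives the 1,3-diacceptor allene, the standard way to allenic esters and ketones.

Step 9
Reactants: 8 benzyl 4,6-bis(benzyloxy)-3-hydroxy-2-[(2-pentyl-1,3-dioxolan-2-yl)methyl]benzoate; 16 tert-butyl 5-oxohexa-2,3-dienoate
Product: 17 tert-butyl (3E)-3-(ArB-oxy)-5-oxohex-3-enoate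
Conditions: K2CO3 (0.3 equiv), MeCN, 0 °C → rt, slow addition of 16
Reagents that add atoms: none
Why: Oxa-Michael addition of the phenoxide to the central carbon of the allene, which is activated from both ends and is sterically open, so the two ortho substituents of 8 should be tolerated; the ketone-conjugated E enol ether is the expected thermodynamic product, and any Z or ester-conjugated isomer is carried on, because step 10 goes through one common dianion.

Step 10
Reactants: 17 tert-butyl (3E)-3-(ArB-oxy)-5-oxohex-3-enoate; 11 N-methoxy-N-methyl-2-(2-pentyl-1,3-dioxolan-2-yl)acetamide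
Product: 18 tert-butyl (3E)-3-(ArB-oxy)-5,7-dioxo-8-(2-pentyl-1,3-dioxolan-2-yl)oct-3-enoate
Conditions: LiN(iPr)2 (2.3 equiv), THF, −78 °C; then 11, −78 → −30 °C; aq. NH4Cl; crude product used directly
Reagents that add atoms: none
Why: Terminal C-acylation of a dienolate dianion, as in the γ-acylation of β-keto ester dianions: the first equivalent of base removes the C8a proton, the second the methyl proton, and the last-formed, least stabilized carbanion (C5) attacks the Weinreb amide, whose chelated adduct releases the C4a ketone only on work-up; in the dianion both the ester and the C6 carbonyl are enolates, so it cannot cyclize on itself.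

Step 11
Reactants: 18 tert-butyl (3E)-3-(ArB-oxy)-5,7-dioxo-8-(2-pentyl-1,3-dioxolan-2-yl)oct-3-enoate
Product: 20 tert-butyl 2-(ArB-oxy)-4-hydroxy-6-[(2-pentyl-1,3-dioxolan-2-yl)methyl]benzoate, via cyclic aldol adduct 19 (not isolated)
Conditions: Cs2CO3 (1.5 equiv), THF/tBuOH (10:1), rt → 40 °C; then AcOH
Reagents that add atoms: none
Why: Proposed new method: carbonate first gives the C5 diketone enolate, but proton exchange also populates the anion at C8a (α to the ester, γ to the β-aryloxy enone), whose carbon adds to the C4a ketone to form the C8a–C4a bond and the cyclohexenone 19; E1cB loss of the C4a hydroxyl through the C5 enolate and enolization of the C6 ketone then give the phenol 20. The closest known reaction type is the base-mediated aldol aromatization of 3,5,7-trioxo esters to resorcylates; a chain whose 3-oxo group is replaced by an aryl enol ether has not been shown to do this. Ring A closes in a 6-(enolexo)-exo-trig mode. No stereocentre is set, since the two of 19 disappear on aromatization. The closure needs C8a and C6 on the same side of C7=C8 (the E isomer); the Z isomer and the ester-conjugated tautomer give the same delocalized anion, so the geometry should correct itself. Selectivity is needed against Claisen closure of C5 on the ester (blocked by the tert-butyl group), against attack of the C4a enolate oxygen or an outside nucleophile on C8 with loss of phenol 8 (countered by a non-nucleophilic base, no primary alcohol or hydroxide, and by the C8a anion making C8 electron-rich), and against reaction at C4 or C3 (C3 is a dioxolane, so C4 is only singly activated and there is no second ketone). Loss of water to the arene should make the sequence irreversible.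

Step 12
Reactants: 20 tert-butyl 2-(ArB-oxy)-4-hydroxy-6-[(2-pentyl-1,3-dioxolan-2-yl)methyl]benzoate
Product: 21 tert-butyl 2-(ArB-oxy)-4-methoxy-6-[(2-pentyl-1,3-dioxolan-2-yl)methyl]benzoate
Conditions: MeI, K2CO3, acetone, rt
Reagents that add atoms: iodomethane, CI
Why: Williamson methylation of the only free phenol; no enolizable 1,3-dicarbonyl remains that could be C-methylated.

Step 13
Reactants: 21 tert-butyl 2-(ArB-oxy)-4-methoxy-6-[(2-pentyl-1,3-dioxolan-2-yl)methyl]benzoate
Product: 23 benzyl 4,6-bis(benzyloxy)-3-[(6-methoxy-1-oxo-3-pentyl-1H-isochromen-8-yl)oxy]-2-(2-oxoheptyl)benzoate, via keto acid 22 (not isolated)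
Conditions: CF3CO2H/CH2Cl2/H2O (10:10:1), rt; evaporation; then (CF3CO)2O, CH2Cl2, 0 °C → rt
Reagents that add atoms: water, O
Why: Aqueous acid cleaves the tert-butyl ester and hydrolyses both dioxolanes; the anhydride then activates the only free carboxyl (ring A) as a mixed anhydride, which is captured by the enol of the neighbouring ketone (enol lactonization to the isocoumarin), while ring B, still a benzyl ester, has no acid to activate and should stay open.

Step 14
Reactants: 23 benzyl 4,6-bis(benzyloxy)-3-[(6-methoxy-1-oxo-3-pentyl-1H-isochromen-8-yl)oxy]-2-(2-oxoheptyl)benzoate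
Product: 24 β-collatolic acid, 4,6-dihydroxy-3-[(6-methoxy-1-oxo-3-pentyl-1H-isochromen-8-yl)oxy]-2-(2-oxoheptyl)benzoic acid
Conditions: H2 (1 atm), Pd/C, EtOAc, rt
Reagents that add atoms: none
Why: Hydrogenolysis of two benzyl ethers and one benzyl ester under neutral conditions at low pressure, where the enol lactone double bond, the dialkyl ketone and the diaryl ether are expected to persist; the reaction is stopped once hydrogen uptake for three benzyl groups is complete.

## Compound list

1 | orsellinic acid (2,4-dihydroxy-6-methylbenzoic acid) | Cc1cc(O)cc(O)c1C(=O)O | starting material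
2 | benzyl 2,4-bis(benzyloxy)-6-methylbenzoate | Cc1cc(OCc2ccccc2)cc(OCc2ccccc2)c1C(=O)OCc1ccccc1 | intermediate
3 | benzyl 4,6-bis(benzyloxy)-3-bromo-2-methylbenzoate | Cc1c(Br)c(OCc2ccccc2)cc(OCc2ccccc2)c1C(=O)OCc1ccccc1 | intermediate
4 | N-methoxy-N-methylhexanamide | CCCCCC(=O)N(C)OC | starting material
5 | benzyl 4,6-bis(benzyloxy)-3-bromo-2-(2-oxoheptyl)benzoate | CCCCCC(=O)Cc1c(Br)c(OCc2ccccc2)cc(OCc2ccccc2)c1C(=O)OCc1ccccc1 | intermediate
6 | benzyl 4,6-bis(benzyloxy)-3-bromo-2-[(2-pentyl-1,3-dioxolan-2-yl)methyl]benzoate | CCCCCC1(Cc2c(Br)c(OCc3ccccc3)cc(OCc3ccccc3)c2C(=O)OCc2ccccc2)OCCO1 | intermediate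
7 | benzyl 4,6-bis(benzyloxy)-2-[(2-pentyl-1,3-dioxolan-2-yl)methyl]-3-(4,4,5,5-tetramethyl-1,3,2-dioxaborolan-2-yl)benzoate | CCCCCC1(Cc2c(B3OC(C)(C)C(C)(C)O3)c(OCc3ccccc3)cc(OCc3ccccc3)c2C(=O)OCc2ccccc2)OCCO1 | intermediate
8 | benzyl 4,6-bis(benzyloxy)-3-hydroxy-2-[(2-pentyl-1,3-dioxolan-2-yl)methyl]benzoate (ring B phenol) | CCCCCC1(Cc2c(O)c(OCc3ccccc3)cc(OCc3ccccc3)c2C(=O)OCc2ccccc2)OCCO1 | intermediate
9 | ethyl 3-oxooctanoate | CCCCCC(=O)CC(=O)OCC | starting material
10 | ethyl (2-pentyl-1,3-dioxolan-2-yl)acetate | CCCCCC1(CC(=O)OCC)OCCO1 | intermediate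
11 | N-methoxy-N-methyl-2-(2-pentyl-1,3-dioxolan-2-yl)acetamide | CCCCCC1(CC(=O)N(C)OC)OCCO1 | intermediate
12 | 3-tert-butoxy-3-oxopropanoic acid (mono-tert-butyl malonate) | CC(C)(C)OC(=O)CC(=O)O | starting material
13 | 1-(triphenyl-λ5-phosphanylidene)propan-2-one | CC(=O)C=P(c1ccccc1)(c1ccccc1)c1ccccc1 | starting material
14 | tert-butyl 3-chloro-3-oxopropanoate | CC(C)(C)OC(=O)CC(=O)Cl | intermediate
15 | tert-butyl 3-oxoprop-2-enoate (tert-butoxycarbonylketene) | CC(C)(C)OC(=O)C=C=O | intermediate
16 | tert-butyl 5-oxohexa-2,3-dienoate (racemic allene) | CC(=O)C=C=CC(=O)OC(C)(C)C | intermediate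
17 | tert-butyl (3E)-3-(ArB-oxy)-5-oxohex-3-enoate | CC(C)(C)OC(=O)C/C(Oc1c(CC2(CCCCC)OCCO2)c(C(=O)OCc2ccccc2)c(OCc2ccccc2)cc1OCc1ccccc1)=C\C(C)=O | intermediate
18 | tert-butyl (3E)-3-(ArB-oxy)-5,7-dioxo-8-(2-pentyl-1,3-dioxolan-2-yl)oct-3-enoate (drawn as the diketo form) | CC(C)(C)OC(=O)C/C(Oc1c(CC2(CCCCC)OCCO2)c(C(=O)OCc2ccccc2)c(OCc2ccccc2)cc1OCc1ccccc1)=C\C(=O)CC(=O)CC1(CCCCC)OCCO1 | intermediate
19 | tert-butyl 2-(ArB-oxy)-6-hydroxy-4-oxo-6-[(2-pentyl-1,3-dioxolan-2-yl)methyl]cyclohex-2-ene-1-carboxylate (racemic, mixture of diastereomers) | CC(C)(C)OC(=O)C1C(Oc2c(CC3(CCCCC)OCCO3)c(C(=O)OCc3ccccc3)c(OCc3ccccc3)cc2OCc2ccccc2)=CC(=O)CC1(O)CC1(CCCCC)OCCO1 | intermediate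
20 | tert-butyl 2-(ArB-oxy)-4-hydroxy-6-[(2-pentyl-1,3-dioxolan-2-yl)methyl]benzoate | CCCCCC1(Cc2cc(O)cc(Oc3c(CC4(CCCCC)OCCO4)c(C(=O)OCc4ccccc4)c(OCc4ccccc4)cc3OCc3ccccc3)c2C(=O)OC(C)(C)C)OCCO1 | intermediate
21 | tert-butyl 2-(ArB-oxy)-4-methoxy-6-[(2-pentyl-1,3-dioxolan-2-yl)methyl]benzoate | CCCCCC1(Cc2cc(OC)cc(Oc3c(CC4(CCCCC)OCCO4)c(C(=O)OCc4ccccc4)c(OCc4ccccc4)cc3OCc3ccccc3)c2C(=O)OC(C)(C)C)OCCO1 | intermediate
22 | 2-[3-(benzyloxycarbonyl)-4,6-bis(benzyloxy)-2-(2-oxoheptyl)phenoxy]-4-methoxy-6-(2-oxoheptyl)benzoic acid | CCCCCC(=O)Cc1cc(OC)cc(Oc2c(CC(=O)CCCCC)c(C(=O)OCc3ccccc3)c(OCc3ccccc3)cc2OCc2ccccc2)c1C(=O)O | intermediate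
23 | benzyl 4,6-bis(benzyloxy)-3-[(6-methoxy-1-oxo-3-pentyl-1H-isochromen-8-yl)oxy]-2-(2-oxoheptyl)benzoate | CCCCCc1cc2cc(OC)cc(Oc3c(CC(=O)CCCCC)c(C(=O)OCc4ccccc4)c(OCc4ccccc4)cc3OCc3ccccc3)c2c(=O)o1 | intermediate
24 | β-collatolic acid | CCCCCC(=O)Cc1c(Oc2cc(OC)cc3cc(CCCCC)oc(=O)c23)c(O)cc(O)c1C(=O)O | target

## Step count and least certain steps

Total: 14 steps. Longest linear sequence: 11 steps (steps 1 to 5 and 9 to 14, from 1).

Step 11 (key step, proposed new method).
- What may go wrong: the C4a enolate oxygen may add to C8 and expel the ring B phenoxide (a pyranone-forming addition–elimination) faster than the C8a carbon adds to C4a. The activated enol ether is a leaving-group-bearing acceptor that the free trioxo esters of the known reaction do not have. The diketone enolate may also leave C4a too weakly electrophilic, so that nothing closes.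
- Fallback (known chemistry, ring A no longer built from a chain): it sets out from 1 and 8 and comes back at 23. Orsellinic acid 1 is methylated on the carboxyl and the C4 hydroxyl (MeI, 2 equiv, K2CO3, acetone; the chelated ortho hydroxyl stays free) to methyl 2-hydroxy-4-methoxy-6-methylbenzoate F1. Tf2O and pyridine give methyl 4-methoxy-2-methyl-6-{[(trifluoromethyl)sulfonyl]oxy}benzoate F2. Palladium-catalysed aryl–oxygen coupling of F2 with 8 (Pd(OAc)2, tBuXPhos, K3PO4, toluene, 100 °C) gives benzyl 4,6-bis(benzyloxy)-3-[5-methoxy-2-(methoxycarbonyl)-3-methylphenoxy]-2-[(2-pentyl-1,3-dioxolan-2-yl)methyl]benzoate F3. Lateral lithiation (LiN(iPr)2, −78 °C) and acylation with 4 give benzyl 4,6-bis(benzyloxy)-3-[5-methoxy-2-(methoxycarbonyl)-3-(2-oxoheptyl)phenoxy]-2-[(2-pentyl-1,3-dioxolan-2-yl)methyl]benzoate F4. NaH in THF closes the enol lactone with loss of methanol to benzyl 4,6-bis(benzyloxy)-3-[(6-methoxy-1-oxo-3-pentyl-1H-isochromen-8-yl)oxy]-2-[(2-pentyl-1,3-dioxolan-2-yl)methyl]benzoate F5, and aqueous CF3CO2H removes the dioxolane to give 23.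

Step 10.
- What may go wrong: proton transfer from the α-CH2 of 11 to the dianion (with opening of the dioxolane of the deprotonated amide by β-elimination) may outrun the slow addition to the amide carbonyl. Excess base may also deprotonate the benzylic CH2 of ring B.
- Fallback (aldol addition and oxidation in place of acylation): it sets out from 10 and 17 and comes back at 18. Ester 10 is reduced with iBu2AlH at −78 °C to (2-pentyl-1,3-dioxolan-2-yl)acetaldehyde F6. The dianion of 17 adds to this far more electrophilic aldehyde at −78 °C to give tert-butyl (3E)-3-(ArB-oxy)-7-hydroxy-5-oxo-8-(2-pentyl-1,3-dioxolan-2-yl)oct-3-enoate F7 (racemic). Dess–Martin periodinane buffered with NaHCO3 oxidizes the β-hydroxy ketone to 18.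

Step 8.
- What may go wrong: the ylide may be C-acylated by the acid chloride or by the ketene instead of olefinating it, and the doubly activated allene may oligomerize on concentration.
- Fallback (ynone in place of the allene): it sets out from 8 and comes back at 17. CuI-catalysed coupling of but-3-yn-2-ol with tert-butyl diazoacetate in MeCN gives tert-butyl 5-hydroxyhex-3-ynoate F8 (racemic). MnO2 oxidizes it to tert-butyl 5-oxohex-3-ynoate F9. Under the conditions of step 9, F9 takes up the phenoxide of 8 at the same carbon (directly, or after base isomerization to 16) to give 17.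

Step 5.
- What may go wrong: oxidative addition and transmetalation at a bromide flanked by a benzyloxy group and a neopentyl-type arm may be slow, so that reduction of the C–Br bond to C–H takes over.
- Fallback (oxygen introduced before the arm, with a temporary allyl ether): it sets out from 3 and comes back at 8. The less hindered bromide 3 is borylated under the same conditions to benzyl 4,6-bis(benzyloxy)-2-methyl-3-(4,4,5,5-tetramethyl-1,3,2-dioxaborolan-2-yl)benzoate F10 and oxidized (H2O2, NaOH) to benzyl 4,6-bis(benzyloxy)-3-hydroxy-2-methylbenzoate F11. Allyl bromide and K2CO3 give benzyl 4,6-bis(benzyloxy)-2-methyl-3-(prop-2-en-1-yloxy)benzoate F12. Lateral lithiation and acylation with 4, as in step 3, give benzyl 4,6-bis(benzyloxy)-2-(2-oxoheptyl)-3-(prop-2-en-1-yloxy)benzoate F13. Ketalization as in step 4 gives benzyl 4,6-bis(benzyloxy)-2-[(2-pentyl-1,3-dioxolan-2-yl)methyl]-3-(prop-2-en-1-yloxy)benzoate F14, and Pd(PPh3)4 with morpholine removes the allyl group to give 8.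

Step 14.
- What may go wrong: saturation of the C3=C4 bond of the enol lactone may compete with the slow cleavage of the hindered benzyl ester.
- Fallback (Lewis-acid debenzylation in place of hydrogenolysis): it sets out from 23 and ends at 24. BCl3 with pentamethylbenzene as cation scavenger in CH2Cl2 at −78 °C cleaves the two aryl benzyl ethers and the benzyl ester without hydrogen; the C6 methyl ether is not next to a carbonyl and should stay. No new compound is made.

## Further compounds

F1 | step 11 | methyl 2-hydroxy-4-methoxy-6-methylbenzoate | COC(=O)c1c(C)cc(OC)cc1O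
F2 | step 11 | methyl 4-methoxy-2-methyl-6-{[(trifluoromethyl)sulfonyl]oxy}benzoate | COC(=O)c1c(C)cc(OC)cc1OS(=O)(=O)C(F)(F)F
F3 | step 11 | benzyl 4,6-bis(benzyloxy)-3-[5-methoxy-2-(methoxycarbonyl)-3-methylphenoxy]-2-[(2-pentyl-1,3-dioxolan-2-yl)methyl]benzoate | COC(=O)c1c(C)cc(OC)cc1Oc1c(CC2(CCCCC)OCCO2)c(C(=O)OCc2ccccc2)c(OCc2ccccc2)cc1OCc1ccccc1
F4 | step 11 | benzyl 4,6-bis(benzyloxy)-3-[5-methoxy-2-(methoxycarbonyl)-3-(2-oxoheptyl)phenoxy]-2-[(2-pentyl-1,3-dioxolan-2-yl)methyl]benzoate | COC(=O)c1c(CC(=O)CCCCC)cc(OC)cc1Oc1c(CC2(CCCCC)OCCO2)c(C(=O)OCc2ccccc2)c(OCc2ccccc2)cc1OCc1ccccc1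
F5 | step 11 | benzyl 4,6-bis(benzyloxy)-3-[(6-methoxy-1-oxo-3-pentyl-1H-isochromen-8-yl)oxy]-2-[(2-pentyl-1,3-dioxolan-2-yl)methyl]benzoate | CCCCCc1cc2cc(OC)cc(Oc3c(CC4(CCCCC)OCCO4)c(C(=O)OCc4ccccc4)c(OCc4ccccc4)cc3OCc3ccccc3)c2c(=O)o1
F6 | step 10 | (2-pentyl-1,3-dioxolan-2-yl)acetaldehyde | CCCCCC1(CC=O)OCCO1
F7 | step 10 | tert-butyl (3E)-3-(ArB-oxy)-7-hydroxy-5-oxo-8-(2-pentyl-1,3-dioxolan-2-yl)oct-3-enoate (racemic) | CC(C)(C)OC(=O)C/C(Oc1c(CC2(CCCCC)OCCO2)c(C(=O)OCc2ccccc2)c(OCc2ccccc2)cc1OCc1ccccc1)=C\C(=O)CC(O)CC1(CCCCC)OCCO1
F8 | step 8 | tert-butyl 5-hydroxyhex-3-ynoate (racemic) | CC(O)C#CCC(=O)OC(C)(C)C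
F9 | step 8 | tert-butyl 5-oxohex-3-ynoate | CC(=O)C#CCC(=O)OC(C)(C)C
F10 | step 5 | benzyl 4,6-bis(benzyloxy)-2-methyl-3-(4,4,5,5-tetramethyl-1,3,2-dioxaborolan-2-yl)benzoate | Cc1c(B2OC(C)(C)C(C)(C)O2)c(OCc2ccccc2)cc(OCc2ccccc2)c1C(=O)OCc1ccccc1
F11 | step 5 | benzyl 4,6-bis(benzyloxy)-3-hydroxy-2-methylbenzoate | Cc1c(O)c(OCc2ccccc2)cc(OCc2ccccc2)c1C(=O)OCc1ccccc1
F12 | step 5 | benzyl 4,6-bis(benzyloxy)-2-methyl-3-(prop-2-en-1-yloxy)benzoate | Cc1c(OCC=C)c(OCc2ccccc2)cc(OCc2ccccc2)c1C(=O)OCc1ccccc1
F13 | step 5 | benzyl 4,6-bis(benzyloxy)-2-(2-oxoheptyl)-3-(prop-2-en-1-yloxy)benzoate | CCCCCC(=O)Cc1c(OCC=C)c(OCc2ccccc2)cc(OCc2ccccc2)c1C(=O)OCc1ccccc1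
F14 | step 5 | benzyl 4,6-bis(benzyloxy)-2-[(2-pentyl-1,3-dioxolan-2-yl)methyl]-3-(prop-2-en-1-yloxy)benzoate | CCCCCC1(Cc2c(OCC=C)c(OCc3ccccc3)cc(OCc3ccccc3)c2C(=O)OCc2ccccc2)OCCO1
F0 | step 14 | none | none
A1 | alternative 1 | 2-[3-(benzyloxycarbonyl)-4,6-bis(benzyloxy)-2-(2-oxoheptyl)phenoxy]-4-methoxy-6-(2-oxoheptyl)benzoic acid (same compound as 22) | CCCCCC(=O)Cc1cc(OC)cc(Oc2c(CC(=O)CCCCC)c(C(=O)OCc3ccccc3)c(OCc3ccccc3)cc2OCc2ccccc2)c1C(=O)O
A2 | alternative 1 | 2-[3-(benzyloxycarbonyl)-4,6-bis(benzyloxy)-2-methylphenoxy]-4-methoxy-6-methylbenzoic acid | Cc1cc(OC)cc(Oc2c(C)c(C(=O)OCc3ccccc3)c(OCc3ccccc3)cc2OCc2ccccc2)c1C(=O)O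
A3 | alternative 2 | prop-2-en-1-yl 3-[(6-methoxy-1-oxo-3-pentyl-1H-isochromen-8-yl)oxy]-4,6-dioxo-2-[(2-pentyl-1,3-dioxolan-2-yl)methyl]cyclohexane-1-carboxylate (racemic, all-trans, one enantiomer drawn) | CCCCCC1(C[C@@H]2[C@@H](Oc3cc(OC)cc4cc(CCCCC)oc(=O)c34)C(=O)CC(=O)[C@H]2C(=O)OCC=C)OCCO1
A4 | alternative 2 | prop-2-en-1-yl 3-oxobutanoate (allyl acetoacetate) | CC(=O)CC(=O)OCC=C
A5 | alternative 2 | methyl 2-[(6-methoxy-1-oxo-3-pentyl-1H-isochromen-8-yl)oxy]-4-(2-pentyl-1,3-dioxolan-2-yl)but-2-enoate (alkene geometry not fixed) | CCCCCC1(CC=C(Oc2cc(OC)cc3cc(CCCCC)oc(=O)c23)C(=O)OC)OCCO1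
A6 | alternative 3 | benzyl 4,6-bis(benzyloxy)-3-[(6-methoxy-1-oxo-3-pentyl-1H-isochromen-8-yl)oxy]-2-(2-oxoheptyl)benzoate (same compound as 23) | CCCCCc1cc2cc(OC)cc(Oc3c(CC(=O)CCCCC)c(C(=O)OCc4ccccc4)c(OCc4ccccc4)cc3OCc3ccccc3)c2c(=O)o1
A7 | alternative 3 | benzyl 4,6-bis(benzyloxy)-3-{[(1E,3E)-4-(3-chloro-2-oxo-6-pentyl-2H-pyran-4-yl)-3-methoxybuta-1,3-dien-1-yl]oxy}-2-(2-oxoheptyl)benzoate | CCCCCc1cc(/C=C(OC)\C=C\Oc2c(CC(=O)CCCCC)c(C(=O)OCc3ccccc3)c(OCc3ccccc3)cc2OCc2ccccc2)c(Cl)c(=O)o1
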